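**Conventions.** Flavanone atoms are O1, C2, C3, C4; ring A is the 5,7-dioxygenated benzo ring, ring C the pyranone, ring B the 3,5-dimethoxy-4-oxyphenyl ring, ring D the 4-hydroxyphenyl ring. The side chain is C7 (benzylic carbinol), C8 (aryloxy methine), C9 (hydroxymethyl). The target is 19; all other numbers are fixed by the steps below.

## Analysis of the target

The target is a flavonolignan: a (2S)-5,7-dihydroxyflavanone (rings A and C) whose ring B is 3,5-dimethoxylated, with the ring B oxygen at C4' etherified by C8 of a 1-(4-hydroxyphenyl)propane-1,3-diol chain. There are three stereocentres: C2 (S), C7 (R) and C8 (R). C7 and C8 are adjacent and threo, meaning the hydroxyl and the aryloxy group are syn when the chain ring D–C7–C8–C9 is drawn extended. C2 is separated from this pair by the whole of ring B, so neither unit can relay configuration to the other. Ring C opens under base by retro-oxa-Michael reaction to the 2'-hydroxychalcone, which erases C2. C7 is a para-oxygenated benzylic carbinol that ionises under acid and can be lost on hydrogenolysis. Three phenols, one primary alcohol and one secondary alcohol must be told apart. The ether at C8 joins a secondary carbon to a phenol oxygen flanked by two methoxy groups, so it is crowded and is best made early on a small fragment. The strategy rests on that same oxygen: it sits alpha to C7, so if C7 is an aldehyde carbon, the carbonyl oxygen and the C8 ether oxygen (supported by a neighbouring methoxy group) can hold magnesium in a five-membered chelate. One purchased centre at C8 can then set C7 when ring D is delivered as a nucleophile.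

## Retrosynthetic reasoning

**Protecting groups (19 ⇐ 18 ⇐ 17).** The three phenols are carried as benzyl ethers and removed last, because hydrogenolysis is neutral and so spares both C2 (base-labile) and C7 (acid-labile). The two alcohols are carried as silyl ethers, removed one step earlier from 17 while ring D is still benzylated and the C7 carbinol is therefore less prone to ionise.

**C2–C1' bond (17 ⇐ 13 + 16).** The bond between ring C and ring B is cut to give chromone 16 and arylboronic acid 13. This is the only disconnection that creates C2 by itself, so a chiral catalyst can set it without reference to the remote C7/C8 pair. It also delivers ring C at the flavanone oxidation level. The forward reaction must add the aryl group to one face of C2=C3 without base.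

**Chromone (16 ⇐ 14).** Ring C of 16 is closed from the acetyl group and the free phenol of acetophenone 14 with a one-carbon amide acetal, via enaminone 15.

**C1'–B bond (13 ⇐ 10 ⇐ 9).** The boronic acid comes from aryl bromide 10 by halogen–metal exchange and borate trapping. The bromine is carried from phenol 4 as a placeholder for C1'. The C7 hydroxyl of 9 is silylated first, since a free carbinol would interfere with the organolithium and with the divalent palladium catalyst.

**C7–ring D bond (9 ⇐ 6 + 8), the key disconnection.** Cutting between C7 and ring D gives aldehyde 6 and Grignard reagent 8. It is cut here rather than at C7–C8 because the aldehyde then retains the C8 aryloxy oxygen in the alpha position, which is the handle for chelation. The forward reaction must add the aryl group syn to that oxygen, giving the threo 7R,8R pattern, without enolising C8.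

**C8–O bond and chiral pool (6 ⇐ 5 ⇐ 3 + 4; 3 ⇐ 2 ⇐ 1).** Aldehyde 6 is the half-reduced form of ester 5. The hindered aryl ether of 5 is made by inverting displacement of the secondary hydroxyl of 3 by phenol 4, so the S glycerate becomes the R ether. An alpha-hydroxy ester is among the best carbons for such a substitution. Compound 3 is the primary silyl ether of diol 2, released from the commercial acetonide 1. The bulky silyl group on O9 both distinguishes O9 from O7 for the rest of the route and keeps O9 from chelating. Reagent 8 is made from bromide 7.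

## Alternatives that were turned down

**Alternative 1:** Ring C is opened at O1–C2 and C3–C4. Ring A becomes salicylaldehyde A1, C4 gains a methoxy group from orthoester A2, and C2–C3 is the vinyl group of styrene A3, which carries the complete protected side chain. In the forward step, acid turns A1 and A2 into an O-methyl oxocarbenium ion with ortho-quinone methide character. This adds to A3 in a polar [4+2] cycloaddition and gives the 4-methoxyflavan A4.
- For it: two bonds and ring C form in one convergent step from cheap components, with reliable regiochemistry. On bond economy for ring C it is stronger than the chosen route.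
- Against it: C4 arrives as a methyl ether and must be taken to the ketone in a molecule with a second electron-rich benzylic position (C7) and three benzyl ethers. The only stereocontrol offered is C4 relative to C2, and C4 is then destroyed.
- Against it: the side-chain centres are too far across ring B to bias the face of the styrene, so both C2 epimers are expected, differing only at a remote centre. The acid also threatens the C7 benzylic silyl ether and can polymerise an electron-rich styrene.
- Against it: it does not address C7/C8 at all; A3 would itself have to come from something like 10 plus a vinylation.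
- In its place the chosen route takes ring C ready-made at the correct oxidation level (16) and sets C2 by a catalyst.

**Alternative 2:** The C7–C8 bond is cut. C8 becomes the alpha carbon of aryloxyacetyl imide A5 on an (S)-4-benzyloxazolidinone, and C7 comes from aldehyde A6. In the forward step a dialkylboron triflate and a tertiary amine give the Z boron enolate, which reacts through a chair Zimmerman–Traxler transition state to give syn-aldol A7 with both centres set.
- For it: both centres are under reagent control with an inherently syn (threo) outcome, and no configurationally fragile alpha-aryloxy aldehyde is involved. On stereochemical reliability at C7/C8 it is stronger than the chosen route, which depends on a weakly basic aryl ether oxygen holding a chelate.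
- Against it: the ether oxygen of A5 with its two methoxy neighbours can sequester boron and disturb enolisation. A6 is an electron-rich, slow electrophile and its aldolate is prone to retro-aldol reaction.
- Against it: the auxiliary is stoichiometric and costs steps to attach and remove. Reductive removal gives a 1,3-diol whose C7 and C9 hydroxyls then need a selective differentiation.
- In its place the chosen route buys C8 from the chiral pool, needs no auxiliary, reaches the aldehyde in four steps with O9 already distinguished, and keeps a second, independent way to correct C7 by oxidation and reduction.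

**Alternative 3:** The C2–C1' bond is cut, giving the chromone 16 and a bis-silylated arylboronic acid A8. In the forward step a cationic divalent palladium pyridine–oxazoline catalyst transmetalates with A8, inserts the aryl group across C2=C3 and is released by protonolysis, giving the protected flavanone A9 with C2 set by the ligand.
- For it: C2 is set late, catalytically and independently of C7/C8, at the right oxidation level and under neutral conditions. On the C2 problem it is as strong as the chosen plan, because the chosen plan uses the same construction in step 10.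
- Against it as the central idea: it presupposes the side chain and says nothing about how the threo C7/C8 ether is obtained, which is the harder stereochemical problem.
- Against it: its characteristic risk (a deactivated, peri-substituted 5,7-dioxygenated acceptor and a protodeboronation-prone electron-rich boronic acid) falls on the most valuable intermediate.
- The chosen strategy adds the upstream solution for C7/C8 from one purchased centre and places its own characteristic risk early, on inexpensive material.

Key step: step 6

**Assumptions.** (R)-t-BuPyOx is assumed to deliver the aryl group to the face of 16 that gives 2S, by analogy with the facial sense known for cyclic enones; C2 is purely catalyst-controlled, so the antipodal ligand would be used if the sense proved opposite. Acetophenone 14 is taken as a commercial compound.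

## Route

Step 1
Reactants: 1 methyl (S)-2,2-dimethyl-1,3-dioxolane-4-carboxylate
Product: 2 methyl (S)-2,3-dihydroxypropanoate
Conditions: p-TsOH·H2O (5 mol%), MeOH, rt; then NaHCO3, filter, concentrate
Reagents that add atoms: none
Why: Acid-catalysed transacetalisation of the isopropylidene acetal in methanol; the methyl ester cannot be changed by the solvent and C2 is not involved, so the S centre is carried over.

Step 2
Reactants: 2 methyl (S)-2,3-dihydroxypropanoate
Product: 3 methyl (S)-2-hydroxy-3-[(triisopropylsilyl)oxy]propanoate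
Conditions: i-Pr3SiCl (1.05 equiv), imidazole, CH2Cl2, 0 °C → rt
Reagents that add atoms: chlorotriisopropylsilane, CC(C)[Si](Cl)(C(C)C)C(C)C
Why: Silylation with a bulky silyl chloride should select the unhindered primary hydroxyl over the secondary one, which is deactivated by the adjacent ester. The large silyl group is also what later keeps O9 out of any chelate.

Step 3
Reactants: 3 methyl (S)-2-hydroxy-3-[(triisopropylsilyl)oxy]propanoate; 4 4-bromo-2,6-dimethoxyphenol
Product: 5 methyl (R)-2-(4-bromo-2,6-dimethoxyphenoxy)-3-[(triisopropylsilyl)oxy]propanoate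
Conditions: PPh3 (1.3 equiv), DIAD (1.3 equiv), THF, 0 °C → rt
Reagents that add atoms: none
Why: Mitsunobu etherification; the phenoxide displaces the alkoxyphosphonium group at C2 by SN2 with inversion, S to R. Alpha-hydroxy esters are good substrates because the ester accelerates SN2 and suppresses ionisation.

Step 4
Reactants: 5 methyl (R)-2-(4-bromo-2,6-dimethoxyphenoxy)-3-[(triisopropylsilyl)oxy]propanoate
Product: 6 (R)-2-(4-bromo-2,6-dimethoxyphenoxy)-3-[(triisopropylsilyl)oxy]propanal
Conditions: i-Bu2AlH (1.1 equiv), CH2Cl2, −78 °C; MeOH, then aq. potassium sodium tartrate; used crude at once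
Reagents that add atoms: none
Why: Partial reduction of an ester with i-Bu2AlH at low temperature; the alpha-aryloxy group stabilises the tetrahedral aluminium hemiacetal by chelation, so the aldehyde is released only on work-up. The aldehyde is enolisable at C8 and is therefore kept cold and not purified.

Step 5
Reactants: 7 1-(benzyloxy)-4-bromobenzene
Product: 8 [4-(benzyloxy)phenyl]magnesium bromide (solution in Et2O)
Conditions: Mg turnings, I2 (cat.), Et2O, reflux
Reagents that add atoms: magnesium, [Mg]
Why: Grignard formation by insertion of magnesium into the aryl bromide; the benzyl aryl ether is inert. Diethyl ether is used so that no strongly coordinating solvent enters step 6.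

Step 6
Reactants: 6 (R)-2-(4-bromo-2,6-dimethoxyphenoxy)-3-[(triisopropylsilyl)oxy]propanal; 8 [4-(benzyloxy)phenyl]magnesium bromide
Product: 9 (1R,2R)-1-[4-(benzyloxy)phenyl]-2-(4-bromo-2,6-dimethoxyphenoxy)-3-[(triisopropylsilyl)oxy]propan-1-ol
Conditions: MgBr2·OEt2 (2 equiv), CH2Cl2, −78 °C, 20 min; then 8 (2 equiv, Et2O), −78 °C; aq. NH4Cl at −78 °C
Reagents that add atoms: none
Why: This is a Cram-chelate addition of an aryl Grignard reagent to an alpha-alkoxy aldehyde, the closest known reaction type being chelation-controlled Grignard addition to 2-alkoxy and 2-aryloxy aldehydes. MgBr2 binds the aldehyde oxygen and the C8 aryloxy oxygen, supported by one flanking methoxy group, in a five-membered chelate that holds C7=O and C8–O syn-periplanar. The two faces of the carbonyl then differ by hydrogen versus the silyloxymethyl group at C8, and the aryl group enters along the Bürgi–Dunitz path past the hydrogen. This forms the C7–ring D bond and the C7 centre as R, syn (threo) to the 8R centre, which is the only controlling element; no ring is closed. The selectivity needed is threo over the Felkin–Anh erythro adduct, and it should be secured by precomplexation in non-coordinating CH2Cl2 at −78 °C and by keeping THF out. The triisopropylsilyl ether is too bulky and too weakly basic to form the competing six-membered chelate through O9, which would lead to erythro. Low temperature and immediate use of crude 6 protect the enolisable C8 centre, and an aryl bromide does not exchange with an aryl Grignard reagent at −78 °C.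

Step 7
Reactants: 9 (1R,2R)-1-[4-(benzyloxy)phenyl]-2-(4-bromo-2,6-dimethoxyphenoxy)-3-[(triisopropylsilyl)oxy]propan-1-ol
Product: 10 (1R,2R)-1-[4-(benzyloxy)phenyl]-2-(4-bromo-2,6-dimethoxyphenoxy)-1-[(tert-butyldimethylsilyl)oxy]-3-[(triisopropylsilyl)oxy]propane
Conditions: t-BuMe2SiOTf (1.5 equiv), 2,6-lutidine, CH2Cl2, 0 °C
Reagents that add atoms: tert-butyldimethylsilyl trifluoromethanesulfonate, CC(C)(C)[Si](C)(C)OS(=O)(=O)C(F)(F)F
Why: Silylation of a hindered secondary benzylic alcohol with a silyl triflate and a non-nucleophilic base. The free carbinol would be deprotonated in step 8 and could be oxidised by divalent palladium in step 10; no stereocentre is touched.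

Step 8
Reactants: 10 (1R,2R)-1-[4-(benzyloxy)phenyl]-2-(4-bromo-2,6-dimethoxyphenoxy)-1-[(tert-butyldimethylsilyl)oxy]-3-[(triisopropylsilyl)oxy]propane
Product: 13 (4-{[(1R,2R)-1-[4-(benzyloxy)phenyl]-1-[(tert-butyldimethylsilyl)oxy]-3-[(triisopropylsilyl)oxy]propan-2-yl]oxy}-3,5-dimethoxyphenyl)boronic acid, via aryllithium 11 (not isolated), via lithium aryl(triisopropoxy)borate 12 (not isolated)
Conditions: B(Oi-Pr)3 (1.5 equiv), THF/toluene, −78 °C, then n-BuLi (1.2 equiv) dropwise; aq. NH4Cl, rt
Reagents that add atoms: triisopropyl borate, CC(C)OB(OC(C)C)OC(C)C; water, O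
Why: Bromine–lithium exchange with the borate already in the flask (in-situ quench), then hydrolysis of the borate complex. At −78 °C exchange is much faster than attack of n-BuLi on the borate or deprotonation of the benzylic positions, and the silyl and benzyl ethers are inert.

Step 9
Reactants: 14 1-[2,4-bis(benzyloxy)-6-hydroxyphenyl]ethan-1-one
Product: 16 5,7-bis(benzyloxy)-4H-chromen-4-one, via enaminone 15 (not isolated)
Conditions: Me2NCH(OMe)2, toluene, 100 °C; concentrate; then conc. HCl, CH2Cl2, rt
Reagents that add atoms: N,N-dimethylformamide dimethyl acetal, COC(OC)N(C)C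
Why: Condensation of the methyl ketone with the amide acetal gives the beta-dimethylamino enone; acid then triggers conjugate addition of the phenol oxygen and loss of dimethylamine (enaminone route to chromones). Aryl benzyl ethers should tolerate the brief acid treatment at room temperature.

Step 10
Reactants: 13 (4-{[(1R,2R)-1-[4-(benzyloxy)phenyl]-1-[(tert-butyldimethylsilyl)oxy]-3-[(triisopropylsilyl)oxy]propan-2-yl]oxy}-3,5-dimethoxyphenyl)boronic acid; 16 5,7-bis(benzyloxy)-4H-chromen-4-one
Product: 17 (2S)-5,7-bis(benzyloxy)-2-(4-{[(1R,2R)-1-[4-(benzyloxy)phenyl]-1-[(tert-butyldimethylsilyl)oxy]-3-[(triisopropylsilyl)oxy]propan-2-yl]oxy}-3,5-dimethoxyphenyl)chroman-4-one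
Conditions: Pd(OCOCF3)2 (5 mol%), (R)-t-BuPyOx (6 mol%), NH4PF6 (30 mol%), H2O (5 equiv), 16 (1.5 equiv), ClCH2CH2Cl, 60 °C
Reagents that add atoms: none
Why: Catalytic asymmetric conjugate addition of an arylboronic acid to a chromone; transmetalation gives a cationic aryl–palladium species whose ligand selects the enantiotopic face of C2=C3 for insertion, and water protonates the palladium enolate. C2 is set by the ligand alone because C7 and C8 are too remote to interfere. The neutral medium avoids ring opening of the flavanone.

Step 11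
Reactants: 17 (2S)-5,7-bis(benzyloxy)-2-(4-{[(1R,2R)-1-[4-(benzyloxy)phenyl]-1-[(tert-butyldimethylsilyl)oxy]-3-[(triisopropylsilyl)oxy]propan-2-yl]oxy}-3,5-dimethoxyphenyl)chroman-4-one
Product: 18 (2S)-5,7-bis(benzyloxy)-2-(4-{[(1R,2R)-1-[4-(benzyloxy)phenyl]-1,3-dihydroxypropan-2-yl]oxy}-3,5-dimethoxyphenyl)chroman-4-one
Conditions: HF·pyridine, pyridine, THF, 0 °C → rt
Reagents that add atoms: none
Why: Fluoride cleavage of both silyl ethers. The buffered, weakly acidic fluoride source avoids the base-promoted retro-oxa-Michael opening of ring C that would scramble C2, and should not ionise C7 while ring D still carries its benzyl ether.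

Step 12
Reactants: 18 (2S)-5,7-bis(benzyloxy)-2-(4-{[(1R,2R)-1-[4-(benzyloxy)phenyl]-1,3-dihydroxypropan-2-yl]oxy}-3,5-dimethoxyphenyl)chroman-4-one
Product: 19 (2S)-5,7-dihydroxy-2-(4-{[(1R,2R)-1,3-dihydroxy-1-(4-hydroxyphenyl)propan-2-yl]oxy}-3,5-dimethoxyphenyl)chroman-4-one
Conditions: H2 (1 atm), Pd/C (10 wt%), EtOAc/MeOH, rt; stop at full conversion
Reagents that add atoms: none
Why: Heterogeneous hydrogenolysis of three aryl benzyl ethers under neutral conditions. The O–CH2Ph bonds of phenol ethers should cleave much faster than the benzylic C7–OH and C2–O1 bonds or the aryl ketone, and the absence of acid and base leaves C2, C7 and C8 intact.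

## Compound list

1 | methyl (S)-2,2-dimethyl-1,3-dioxolane-4-carboxylate | COC(=O)[C@@H]1COC(C)(C)O1 | starting material
2 | methyl (S)-2,3-dihydroxypropanoate | COC(=O)[C@@H](O)CO | intermediate
3 | methyl (S)-2-hydroxy-3-[(triisopropylsilyl)oxy]propanoate | COC(=O)[C@@H](O)CO[Si](C(C)C)(C(C)C)C(C)C | intermediate
4 | 4-bromo-2,6-dimethoxyphenol | COc1cc(Br)cc(OC)c1O | starting material
5 | methyl (R)-2-(4-bromo-2,6-dimethoxyphenoxy)-3-[(triisopropylsilyl)oxy]propanoate | COc1cc(Br)cc(OC)c1O[C@H](CO[Si](C(C)C)(C(C)C)C(C)C)C(=O)OC | intermediate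
6 | (R)-2-(4-bromo-2,6-dimethoxyphenoxy)-3-[(triisopropylsilyl)oxy]propanal | COc1cc(Br)cc(OC)c1O[C@H](CO[Si](C(C)C)(C(C)C)C(C)C)C=O | intermediate
7 | 1-(benzyloxy)-4-bromobenzene | Brc1ccc(OCc2ccccc2)cc1 | starting material
8 | [4-(benzyloxy)phenyl]magnesium bromide | Br[Mg]c1ccc(OCc2ccccc2)cc1 | intermediate
9 | (1R,2R)-1-[4-(benzyloxy)phenyl]-2-(4-bromo-2,6-dimethoxyphenoxy)-3-[(triisopropylsilyl)oxy]propan-1-ol | COc1cc(Br)cc(OC)c1O[C@H](CO[Si](C(C)C)(C(C)C)C(C)C)[C@H](O)c1ccc(OCc2ccccc2)cc1 | intermediate
10 | (1R,2R)-1-[4-(benzyloxy)phenyl]-2-(4-bromo-2,6-dimethoxyphenoxy)-1-[(tert-butyldimethylsilyl)oxy]-3-[(triisopropylsilyl)oxy]propane | COc1cc(Br)cc(OC)c1O[C@H](CO[Si](C(C)C)(C(C)C)C(C)C)[C@H](O[Si](C)(C)C(C)(C)C)c1ccc(OCc2ccccc2)cc1 | intermediate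
11 | (4-{[(1R,2R)-1-[4-(benzyloxy)phenyl]-1-[(tert-butyldimethylsilyl)oxy]-3-[(triisopropylsilyl)oxy]propan-2-yl]oxy}-3,5-dimethoxyphenyl)lithium | COc1cc([Li])cc(OC)c1O[C@H](CO[Si](C(C)C)(C(C)C)C(C)C)[C@H](O[Si](C)(C)C(C)(C)C)c1ccc(OCc2ccccc2)cc1 | intermediate (not isolated)
12 | lithium (4-{[(1R,2R)-1-[4-(benzyloxy)phenyl]-1-[(tert-butyldimethylsilyl)oxy]-3-[(triisopropylsilyl)oxy]propan-2-yl]oxy}-3,5-dimethoxyphenyl)triisopropoxyborate | [Li+].COc1cc([B-](OC(C)C)(OC(C)C)OC(C)C)cc(OC)c1O[C@H](CO[Si](C(C)C)(C(C)C)C(C)C)[C@H](O[Si](C)(C)C(C)(C)C)c1ccc(OCc2ccccc2)cc1 | intermediate (not isolated)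
13 | (4-{[(1R,2R)-1-[4-(benzyloxy)phenyl]-1-[(tert-butyldimethylsilyl)oxy]-3-[(triisopropylsilyl)oxy]propan-2-yl]oxy}-3,5-dimethoxyphenyl)boronic acid | COc1cc(B(O)O)cc(OC)c1O[C@H](CO[Si](C(C)C)(C(C)C)C(C)C)[C@H](O[Si](C)(C)C(C)(C)C)c1ccc(OCc2ccccc2)cc1 | intermediate
14 | 1-[2,4-bis(benzyloxy)-6-hydroxyphenyl]ethan-1-one | CC(=O)c1c(O)cc(OCc2ccccc2)cc1OCc1ccccc1 | starting material
15 | (E)-1-[2,4-bis(benzyloxy)-6-hydroxyphenyl]-3-(dimethylamino)prop-2-en-1-one | CN(C)/C=C/C(=O)c1c(O)cc(OCc2ccccc2)cc1OCc1ccccc1 | intermediate (not isolated)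
16 | 5,7-bis(benzyloxy)-4H-chromen-4-one | O=c1ccoc2cc(OCc3ccccc3)cc(OCc3ccccc3)c12 | intermediate
17 | (2S)-5,7-bis(benzyloxy)-2-(4-{[(1R,2R)-1-[4-(benzyloxy)phenyl]-1-[(tert-butyldimethylsilyl)oxy]-3-[(triisopropylsilyl)oxy]propan-2-yl]oxy}-3,5-dimethoxyphenyl)chroman-4-one | COc1cc([C@@H]2CC(=O)c3c(OCc4ccccc4)cc(OCc4ccccc4)cc3O2)cc(OC)c1O[C@H](CO[Si](C(C)C)(C(C)C)C(C)C)[C@H](O[Si](C)(C)C(C)(C)C)c1ccc(OCc2ccccc2)cc1 | intermediate
18 | (2S)-5,7-bis(benzyloxy)-2-(4-{[(1R,2R)-1-[4-(benzyloxy)phenyl]-1,3-dihydroxypropan-2-yl]oxy}-3,5-dimethoxyphenyl)chroman-4-one | COc1cc([C@@H]2CC(=O)c3c(OCc4ccccc4)cc(OCc4ccccc4)cc3O2)cc(OC)c1O[C@H](CO)[C@H](O)c1ccc(OCc2ccccc2)cc1 | intermediate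
19 | (2S)-5,7-dihydroxy-2-(4-{[(1R,2R)-1,3-dihydroxy-1-(4-hydroxyphenyl)propan-2-yl]oxy}-3,5-dimethoxyphenyl)chroman-4-one | COc1cc([C@@H]2CC(=O)c3c(O)cc(O)cc3O2)cc(OC)c1O[C@H](CO)[C@H](O)c1ccc(O)cc1 | target

## Step count and risk

Total: 12 steps. Longest linear sequence: 10 steps (steps 1–4, 6–8, 10–12, from 1). Steps 5 and 9 are side branches.

**Step 6 (key step).** The most likely failure is erosion of facial selectivity through incomplete chelation: the aryl ether oxygen is a weak donor and any ether solvent competes for magnesium, so the Felkin–Anh pathway would give the erythro adduct. A second failure is enolisation of the aldehyde by the basic Grignard reagent, which would scramble C8. The fallback sets out from 9 as obtained together with its C7 epimer (1S,2R)-1-[4-(benzyloxy)phenyl]-2-(4-bromo-2,6-dimethoxyphenoxy)-3-[(triisopropylsilyl)oxy]propan-1-ol F1. The mixture is oxidised with Dess–Martin periodinane (NaHCO3 buffer) to (R)-1-[4-(benzyloxy)phenyl]-2-(4-bromo-2,6-dimethoxyphenoxy)-3-[(triisopropylsilyl)oxy]propan-1-one F2. This ketone is reduced with LiBH(s-Bu)3 in THF at −78 °C under Felkin–Anh control (aryloxy group anti to the incoming hydride), which should return the threo alcohol 9. A chelating hydride such as Zn(BH4)2 must not be used here: in a ketone reduction the incoming group is hydrogen rather than aryl, so chelation control would give erythro.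

**Step 10.** Slow insertion is the main risk, because the chromone is deactivated by two donor oxygens and carries a peri benzyloxy group. Protodeboronation of the electron-rich boronic acid would then win, and the facial sense of the ligand is assumed rather than established for this substrate. Adventitious fluoride from the hexafluorophosphate could also loosen the C7 silyl ether. The fallback sets out from 10 and comes back at 17:
- Bromine–lithium exchange (n-BuLi, THF, −78 °C) and quenching with DMF should give 4-{[(1R,2R)-1-[4-(benzyloxy)phenyl]-1-[(tert-butyldimethylsilyl)oxy]-3-[(triisopropylsilyl)oxy]propan-2-yl]oxy}-3,5-dimethoxybenzaldehyde F3.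
- Claisen–Schmidt condensation with 14 (KOH, EtOH, rt) should give the 2'-hydroxychalcone (E)-1-[2,4-bis(benzyloxy)-6-hydroxyphenyl]-3-(4-{[(1R,2R)-1-[4-(benzyloxy)phenyl]-1-[(tert-butyldimethylsilyl)oxy]-3-[(triisopropylsilyl)oxy]propan-2-yl]oxy}-3,5-dimethoxyphenyl)prop-2-en-1-one F4.
- Oxa-Michael cyclisation (NaOAc, EtOH, reflux) should give 17 together with its C2 epimer (2R)-5,7-bis(benzyloxy)-2-(4-{[(1R,2R)-1-[4-(benzyloxy)phenyl]-1-[(tert-butyldimethylsilyl)oxy]-3-[(triisopropylsilyl)oxy]propan-2-yl]oxy}-3,5-dimethoxyphenyl)chroman-4-one F5.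
- The two epimers are separated by preparative chromatography on a chiral stationary phase, and F5 is recycled by base equilibration through F4.
- This fallback gives up catalyst control at C2 in exchange for robust bond formation.

**Step 3.** The phenol is flanked by two methoxy groups, so the SN2 step may be slow. The activated alcohol could then be consumed by alkylation of the reduced azodicarboxylate, and any ionisation at C2 would lower the enantiomeric purity. The fallback sets out from 3 and comes back at 5. Compound 3 is converted with Tf2O and 2,6-lutidine (CH2Cl2, −78 °C) into methyl (S)-3-[(triisopropylsilyl)oxy]-2-{[(trifluoromethyl)sulfonyl]oxy}propanoate F6. The phenoxide of 4 (K2CO3, MeCN, 0 °C → rt) then displaces the triflate with inversion to give 5.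

**Step 8.** Incomplete exchange, or protonation of the aryllithium before it is trapped, would give the debrominated arene. The boronic acid may also lose boron on work-up or during storage. The fallback sets out from 10 and comes back at 13. Miyaura borylation (Pd(dppf)Cl2, B2pin2, KOAc, dioxane, 90 °C, through oxidative addition to zerovalent palladium) should give 2-(4-{[(1R,2R)-1-[4-(benzyloxy)phenyl]-1-[(tert-butyldimethylsilyl)oxy]-3-[(triisopropylsilyl)oxy]propan-2-yl]oxy}-3,5-dimethoxyphenyl)-4,4,5,5-tetramethyl-1,3,2-dioxaborolane F7. The pinacol ester is then cleaved with NaIO4 and NH4OAc in acetone/water to give 13.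

**Step 12.** Over-reduction is the risk: hydrogenolysis of the benzylic C7–OH bond once ring D becomes a free phenol, or of the benzylic C2–O1 bond, or reduction of the ring C ketone. The fallback sets out from 17 and comes back at 19 by reversing the order of the last two steps. Hydrogenolysis of 17 (H2, Pd/C, EtOAc), with the C7 oxygen still shielded by its bulky silyl ether, should give (2S)-2-(4-{[(1R,2R)-1-[(tert-butyldimethylsilyl)oxy]-1-(4-hydroxyphenyl)-3-[(triisopropylsilyl)oxy]propan-2-yl]oxy}-3,5-dimethoxyphenyl)-5,7-dihydroxychroman-4-one F8. Desilylation with HF·pyridine in THF/pyridine then gives 19.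

## Further compounds

F1 | step 6 | (1S,2R)-1-[4-(benzyloxy)phenyl]-2-(4-bromo-2,6-dimethoxyphenoxy)-3-[(triisopropylsilyl)oxy]propan-1-ol | COc1cc(Br)cc(OC)c1O[C@H](CO[Si](C(C)C)(C(C)C)C(C)C)[C@@H](O)c1ccc(OCc2ccccc2)cc1
F2 | step 6 | (R)-1-[4-(benzyloxy)phenyl]-2-(4-bromo-2,6-dimethoxyphenoxy)-3-[(triisopropylsilyl)oxy]propan-1-one | COc1cc(Br)cc(OC)c1O[C@H](CO[Si](C(C)C)(C(C)C)C(C)C)C(=O)c1ccc(OCc2ccccc2)cc1
F3 | step 10 | 4-{[(1R,2R)-1-[4-(benzyloxy)phenyl]-1-[(tert-butyldimethylsilyl)oxy]-3-[(triisopropylsilyl)oxy]propan-2-yl]oxy}-3,5-dimethoxybenzaldehyde | COc1cc(C=O)cc(OC)c1O[C@H](CO[Si](C(C)C)(C(C)C)C(C)C)[C@H](O[Si](C)(C)C(C)(C)C)c1ccc(OCc2ccccc2)cc1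
F4 | step 10 | (E)-1-[2,4-bis(benzyloxy)-6-hydroxyphenyl]-3-(4-{[(1R,2R)-1-[4-(benzyloxy)phenyl]-1-[(tert-butyldimethylsilyl)oxy]-3-[(triisopropylsilyl)oxy]propan-2-yl]oxy}-3,5-dimethoxyphenyl)prop-2-en-1-one | COc1cc(/C=C/C(=O)c2c(O)cc(OCc3ccccc3)cc2OCc2ccccc2)cc(OC)c1O[C@H](CO[Si](C(C)C)(C(C)C)C(C)C)[C@H](O[Si](C)(C)C(C)(C)C)c1ccc(OCc2ccccc2)cc1
F5 | step 10 | (2R)-5,7-bis(benzyloxy)-2-(4-{[(1R,2R)-1-[4-(benzyloxy)phenyl]-1-[(tert-butyldimethylsilyl)oxy]-3-[(triisopropylsilyl)oxy]propan-2-yl]oxy}-3,5-dimethoxyphenyl)chroman-4-one | COc1cc([C@H]2CC(=O)c3c(OCc4ccccc4)cc(OCc4ccccc4)cc3O2)cc(OC)c1O[C@H](CO[Si](C(C)C)(C(C)C)C(C)C)[C@H](O[Si](C)(C)C(C)(C)C)c1ccc(OCc2ccccc2)cc1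
F6 | step 3 | methyl (S)-3-[(triisopropylsilyl)oxy]-2-{[(trifluoromethyl)sulfonyl]oxy}propanoate | COC(=O)[C@@H](OS(=O)(=O)C(F)(F)F)CO[Si](C(C)C)(C(C)C)C(C)C
F7 | step 8 | 2-(4-{[(1R,2R)-1-[4-(benzyloxy)phenyl]-1-[(tert-butyldimethylsilyl)oxy]-3-[(triisopropylsilyl)oxy]propan-2-yl]oxy}-3,5-dimethoxyphenyl)-4,4,5,5-tetramethyl-1,3,2-dioxaborolane | COc1cc(B2OC(C)(C)C(C)(C)O2)cc(OC)c1O[C@H](CO[Si](C(C)C)(C(C)C)C(C)C)[C@H](O[Si](C)(C)C(C)(C)C)c1ccc(OCc2ccccc2)cc1
F8 | step 12 | (2S)-2-(4-{[(1R,2R)-1-[(tert-butyldimethylsilyl)oxy]-1-(4-hydroxyphenyl)-3-[(triisopropylsilyl)oxy]propan-2-yl]oxy}-3,5-dimethoxyphenyl)-5,7-dihydroxychroman-4-one | COc1cc([C@@H]2CC(=O)c3c(O)cc(O)cc3O2)cc(OC)c1O[C@H](CO[Si](C(C)C)(C(C)C)C(C)C)[C@H](O[Si](C)(C)C(C)(C)C)c1ccc(O)cc1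
A1 | alternative 1 | 2,4-bis(benzyloxy)-6-hydroxybenzaldehyde | O=Cc1c(O)cc(OCc2ccccc2)cc1OCc1ccccc1
A2 | alternative 1 | trimethyl orthoformate | COC(OC)OC
A3 | alternative 1 | (1R,2R)-1-[4-(benzyloxy)phenyl]-1,3-bis[(tert-butyldimethylsilyl)oxy]-2-(4-ethenyl-2,6-dimethoxyphenoxy)propane | COc1cc(C=C)cc(OC)c1O[C@H](CO[Si](C)(C)C(C)(C)C)[C@H](O[Si](C)(C)C(C)(C)C)c1ccc(OCc2ccccc2)cc1
A4 | alternative 1 | (2S,4S)-5,7-bis(benzyloxy)-2-(4-{[(1R,2R)-1-[4-(benzyloxy)phenyl]-1,3-bis[(tert-butyldimethylsilyl)oxy]propan-2-yl]oxy}-3,5-dimethoxyphenyl)-4-methoxychromane | COc1cc([C@@H]2C[C@H](OC)c3c(OCc4ccccc4)cc(OCc4ccccc4)cc3O2)cc(OC)c1O[C@H](CO[Si](C)(C)C(C)(C)C)[C@H](O[Si](C)(C)C(C)(C)C)c1ccc(OCc2ccccc2)cc1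
A5 | alternative 2 | (S)-4-benzyl-3-[2-(4-bromo-2,6-dimethoxyphenoxy)acetyl]oxazolidin-2-one | COc1cc(Br)cc(OC)c1OCC(=O)N1C(=O)OC[C@@H]1Cc1ccccc1
A6 | alternative 2 | 4-(benzyloxy)benzaldehyde | O=Cc1ccc(OCc2ccccc2)cc1
A7 | alternative 2 | (S)-4-benzyl-3-[(2S,3R)-3-[4-(benzyloxy)phenyl]-2-(4-bromo-2,6-dimethoxyphenoxy)-3-hydroxypropanoyl]oxazolidin-2-one | COc1cc(Br)cc(OC)c1O[C@@H]([C@H](O)c1ccc(OCc2ccccc2)cc1)C(=O)N1C(=O)OC[C@@H]1Cc1ccccc1
A8 | alternative 3 | (4-{[(1R,2R)-1-[4-(benzyloxy)phenyl]-1,3-bis[(tert-butyldimethylsilyl)oxy]propan-2-yl]oxy}-3,5-dimethoxyphenyl)boronic acid | COc1cc(B(O)O)cc(OC)c1O[C@H](CO[Si](C)(C)C(C)(C)C)[C@H](O[Si](C)(C)C(C)(C)C)c1ccc(OCc2ccccc2)cc1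
A9 | alternative 3 | (2S)-5,7-bis(benzyloxy)-2-(4-{[(1R,2R)-1-[4-(benzyloxy)phenyl]-1,3-bis[(tert-butyldimethylsilyl)oxy]propan-2-yl]oxy}-3,5-dimethoxyphenyl)chroman-4-one | COc1cc([C@@H]2CC(=O)c3c(OCc4ccccc4)cc(OCc4ccccc4)cc3O2)cc(OC)c1O[C@H](CO[Si](C)(C)C(C)(C)C)[C@H](O[Si](C)(C)C(C)(C)C)c1ccc(OCc2ccccc2)cc1
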